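**Retrosynthetic overview**
1. Target ⇐ hydrogenolysis of three 4-tert-butylbenzyl ethers. The ring D hydroxyl sits at the only aromatic C–H of the skeleton with no ortho neighbour, so it comes from a late, sterically governed C–H borylation/oxidation.
2. Lower pyran (ring F) ⇐ primary alcohol ArD–CH2CH2OH + a 2-fluoro-4-alkoxybenzyl alcohol. One hydrogen-borrowing aldol/reduction/SNAr cascade forms C3–C4 and O1–C8a of the lower chroman and sets lower C3.
3. Enabling feature: lower C3 is benzylic to ring D and β to O1, so at the C2-aldehyde level it is an enolisable, stereolabile aldol donor. C4 is a CH2 on C4a and can enter as an aryl aldehyde carbon. O1 sits on C8a, ortho to C4a, so an ortho fluorine makes ring E a C4/C8a bis-electrophile.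
4. Upper pyran (ring C, both upper stereocentres) ⇐ aminocatalytic [4+2] of an arylacetaldehyde with an o-quinone methide stored as an isochroman. This temporary ring also carries the future O1–C2–C3 chain and comes from directed ortho-lithiation of 2-(3-methoxyphenyl)ethanol plus a salicylaldehyde.
5. Order of ring formation: temporary isochroman, then ring C, then ring F.

Key step: step 10

Remark on names: rings A/C are the benzo and pyran rings of the upper chroman, ring B is its 3-aryl group, ring D is the central aryl on upper C4, and rings E/F are the benzo and pyran rings of the lower chroman. TBB is 4-tert-butylbenzyl. Ar* is 2-[(3R,4S)-7-(TBB-oxy)-3-[2-(TBB-oxy)-4,5-dimethoxyphenyl]chroman-4-yl]-3-methoxyphenyl.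

Remark on the protecting group: every ring C–H of a TBB ether has an ortho substituent, so it should escape the borylation of step 11 and still cleave by hydrogenolysis.

Assumption: the sense of induction of the ruthenium catalyst in step 10 is taken by analogy with 2-arylaldehyde reductions; the mirror-image catalyst is used if the sense proves opposite.

Step 1
Reactants: 1 2,4-dihydroxybenzaldehyde
Product: 2 4-(TBB-oxy)-2-hydroxybenzaldehyde
Conditions: 4-tert-butylbenzyl bromide (1.05 equiv), NaHCO3, KI (cat.), MeCN, 80 °C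
Reagents that add atoms: 4-tert-butylbenzyl bromide, CC(C)(C)c1ccc(CBr)cc1
Why: Williamson etherification in which the 2-hydroxyl, held in a hydrogen bond to the formyl group, stays untouched by the weak base, so only the 4-hydroxyl should be alkylated.

Step 2
Reactants: 3 2-hydroxy-4,5-dimethoxybenzaldehyde
Product: 4 2-(TBB-oxy)-4,5-dimethoxybenzaldehyde
Conditions: 4-tert-butylbenzyl bromide, K2CO3, DMF, 60 °C
Reagents that add atoms: 4-tert-butylbenzyl bromide, CC(C)(C)c1ccc(CBr)cc1
Why: Williamson etherification of the only phenol.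

Step 3
Reactants: 4 2-(TBB-oxy)-4,5-dimethoxybenzaldehyde
Product: 5 1-(TBB-oxy)-4,5-dimethoxy-2-(2-methoxyethenyl)benzene (E/Z mixture)
Conditions: (methoxymethyl)triphenylphosphonium chloride, KOtBu, THF, 0 °C → rt
Reagents that add atoms: (methoxymethyl)triphenylphosphonium chloride, COC[P+](c1ccccc1)(c1ccccc1)c1ccccc1.[Cl-]
Why: Wittig methoxymethylenation as a one-carbon homologation; the alkene geometry is lost in step 4 and does not matter.

Step 4
Reactants: 5 1-(TBB-oxy)-4,5-dimethoxy-2-(2-methoxyethenyl)benzene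
Product: 6 [2-(TBB-oxy)-4,5-dimethoxyphenyl]acetaldehyde
Conditions: 2 M aq. HCl/THF (1:4), 40 °C; used without storage
Reagents that add atoms: water, O
Why: Acid-catalysed enol ether hydrolysis to the homologous aldehyde; the aryl benzyl ether is stable to dilute acid.

Step 5
Reactants: 7 2-fluoro-4-hydroxybenzaldehyde
Product: 8 4-(TBB-oxy)-2-fluorobenzaldehyde
Conditions: 4-tert-butylbenzyl bromide, K2CO3, DMF, rt
Reagents that add atoms: 4-tert-butylbenzyl bromide, CC(C)(C)c1ccc(CBr)cc1
Why: Williamson etherification, which at room temperature should be much faster than any fluoride displacement on the phenoxide-deactivated ring.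

Step 6
Reactants: 8 4-(TBB-oxy)-2-fluorobenzaldehyde
Product: 9 [4-(TBB-oxy)-2-fluorophenyl]methanol
Conditions: NaBH4, MeOH/THF, 0 °C
Reagents that add atoms: none
Why: Borohydride reduction of the aldehyde, which gives the redox-neutral partner for step 10.

Step 7
Reactants: 10 2-(3-methoxyphenyl)ethanol; 2 4-(TBB-oxy)-2-hydroxybenzaldehyde
Product: 12 rac-2-(8-methoxyisochroman-1-yl)-5-(TBB-oxy)phenol, via triol 11 (not isolated)
Conditions: 10, n-BuLi (2.3 equiv), TMEDA, Et2O/hexane, 0 °C → rt; sodium salt of 2 (NaH, THF, 0 °C) added at −78 → 0 °C; 1 M HCl work-up; then TsOH·H2O (cat.), CH2Cl2, rt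
Reagents that add atoms: none
Why: Directed ortho-metalation in which the side-chain lithium alkoxide and the methoxy group jointly direct lithiation to the carbon between them (the known route to 8-methoxy-3,4-dihydroisocoumarins); the aryllithium adds to the formyl group of the phenoxide of 2, and acid converts o-hydroxybenzhydrol 11 through its o-quinone methide into the six-membered cyclic ether, whose racemic centre is erased in step 8.

Step 8
Reactants: 12 rac-2-(8-methoxyisochroman-1-yl)-5-(TBB-oxy)phenol; 6 [2-(TBB-oxy)-4,5-dimethoxyphenyl]acetaldehyde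
Product: 14 (3R,4S)-7-(TBB-oxy)-3-[2-(TBB-oxy)-4,5-dimethoxyphenyl]-4-[2-(2-hydroxyethyl)-6-methoxyphenyl]chroman-2-ol (anomer mixture), via quinone methide 13 (not isolated)
Conditions: (R)-α,α-diphenylprolinol trimethylsilyl ether (20 mol %), diphenyl phosphate (30 mol %), 6 (1.5 equiv), CHCl3, 40 °C
Reagents that add atoms: none
Why: Aminocatalytic formal [4+2] annulation (enamine Michael addition to an o-quinone methide, then hemiacetalisation) in which the acid reopens the benzylic C–O bond of 12 to 13, the diphenyl(silyloxy)methyl group shields one enamine face so that C3 should form as (R) (the sense known for this catalyst in Michael additions, transposed to the aryl-substituted enamine), and the anti approach of the two aryl groups should give C4 as (S), the 3,4-trans arrangement that is also the thermodynamic one for the epimerisable α-aryl lactol.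

Step 9
Reactants: 14 (3R,4S)-7-(TBB-oxy)-3-[2-(TBB-oxy)-4,5-dimethoxyphenyl]-4-[2-(2-hydroxyethyl)-6-methoxyphenyl]chroman-2-ol
Product: 15 2-Ar*-ethanol, that is 2-{2-[(3R,4S)-7-(TBB-oxy)-3-[2-(TBB-oxy)-4,5-dimethoxyphenyl]chroman-4-yl]-3-methoxyphenyl}ethanol
Conditions: Et3SiH (3 equiv), BF3·OEt2 (2 equiv), CH2Cl2, −78 → −20 °C
Reagents that add atoms: none
Why: Ionic hydrogenation of the lactol (loss of the anomeric hydroxyl to the cyclic oxocarbenium ion, then hydride transfer from silicon); C4 is untouched, and C3, even if it equilibrates through the oxocarbenium/enol ether pair, should return to the favoured trans arrangement.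

Step 10
Reactants: 15 2-Ar*-ethanol; 9 [4-(TBB-oxy)-2-fluorophenyl]methanol
Product: 20 (3R,4S)-7-(TBB-oxy)-3-[2-(TBB-oxy)-4,5-dimethoxyphenyl]-4-{2-methoxy-6-[(3R)-7-(TBB-oxy)chroman-3-yl]phenyl}chroman, via aldehyde 8 (not isolated), via arylacetaldehyde 16 (not isolated), via enal 17 (not isolated), via saturated aldehyde 18 (not isolated), via fluoro alcohol 19 (not isolated)
Conditions: 9 (2.5 equiv), RuCl2(DMM-SDP)(DACH) (spirobiindane diphosphine/trans-1,2-diaminocyclohexane complex, enantiomer that gives (R) at lower C3; 5 mol %), KOtBu (3 equiv), 1,4-dioxane/DMPU 4:1, argon, sealed tube, 70 °C then 110 °C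
Reagents that add atoms: none
Why: Proposed new method: the divalent ruthenium hydride catalyst should dehydrogenate both primary alcohols reversibly (to 16 and 8), base should condense the only enolisable aldehyde 16 with the non-enolisable, more electrophilic 8 to enal 17, and the stored hydride should return by conjugate and carbonyl reduction (17 → 18 → 19), which forms C3–C4 of the lower chroman, after which the potassium alkoxide of 19 displaces the ortho fluorine and forms O1–C8a. The closest known reaction types are the Guerbet-type β-alkylation of 2-arylethanols with benzylic alcohols under hydrogen-borrowing catalysis, the dynamic kinetic resolution of 2-arylaldehydes by RuCl2(diphosphine)(diamine)/KOtBu reduction, and alkoxide SNAr cyclisations of 3-(2-fluorophenyl)propanols to chromans; their merger in one flask is new. Ring F closes by a 6-exo-trig addition–elimination through a Meisenheimer complex at C8a, helped inductively by the meta alkoxy group of ring E. Lower C3 is set under catalyst control, because 18 epimerises through its enolate faster than it is reduced, the chiral hydride should reduce one epimer preferentially to (R)-19, and the irreversible ring closure takes 19 out of the redox equilibrium and freezes C3. The step needs cross- over self-condensation (secured by the missing α-hydrogens of 8, its excess and the steric bulk around 16), ring closure only after reduction (the allylic alkoxide from (E)-17 holds its oxygen trans to the fluoroarene and cannot reach C8a, whereas the freely rotating alkoxide of 19 can) and intact upper centres (trans-3,4 is the thermodynamic arrangement and upper C3–H is not acidic).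

Step 11
Reactants: 20 (3R,4S)-7-(TBB-oxy)-3-[2-(TBB-oxy)-4,5-dimethoxyphenyl]-4-{2-methoxy-6-[(3R)-7-(TBB-oxy)chroman-3-yl]phenyl}chroman
Product: 21 (3R,4S)-7-(TBB-oxy)-3-[2-(TBB-oxy)-4,5-dimethoxyphenyl]-4-{2-methoxy-4-(4,4,5,5-tetramethyl-1,3,2-dioxaborolan-2-yl)-6-[(3R)-7-(TBB-oxy)chroman-3-yl]phenyl}chroman
Conditions: [Ir(OMe)(cod)]2 (2.5 mol %), 4,4'-di-tert-butyl-2,2'-bipyridine (5 mol %), B2pin2 (1.5 equiv), THF, 70 °C
Reagents that add atoms: bis(pinacolato)diboron, CC1(C)OB(OC1(C)C)B1OC(C)(C)C(C)(C)O1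
Why: Iridium-catalysed arene C–H borylation under steric control, in which the ring D hydrogen para to the upper chroman is the only aromatic C–H of 20 without an ortho substituent (every C–H of rings A, B, E and of the TBB groups has one), so the tris(boryl)iridium catalyst should select it.

Step 12
Reactants: 21 the ring D pinacol boronate
Product: 22 (3R,4S)-7-(TBB-oxy)-3-[2-(TBB-oxy)-4,5-dimethoxyphenyl]-4-{4-hydroxy-2-methoxy-6-[(3R)-7-(TBB-oxy)chroman-3-yl]phenyl}chroman
Conditions: H2O2 (30 % aq.), NaOH (1 M aq.), THF, 0 °C → rt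
Reagents that add atoms: hydrogen peroxide, OO
Why: Oxidation of the aryl boronate by hydroperoxide (1,2-aryl shift from boron to oxygen, then hydrolysis), which places the hydroxyl exactly where the boron was.

Step 13
Reactants: 22 the tris-TBB ether of the target
Product: 23 (3R,4S)-3-(2-hydroxy-4,5-dimethoxyphenyl)-4-{4-hydroxy-2-[(3R)-7-hydroxychroman-3-yl]-6-methoxyphenyl}chroman-7-ol (target)
Conditions: H2 (1 atm), 10 % Pd/C, EtOAc/MeOH 1:1, rt
Reagents that add atoms: none
Why: Hydrogenolysis of the three benzylic aryl ethers on palladium; the chroman C–O bonds are not benzylic and the diarylmethine and methyl ethers are inert, so no stereocentre should be touched.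

**Compound list**
1 | 2,4-dihydroxybenzaldehyde | O=Cc1ccc(O)cc1O | starting material
2 | 4-(TBB-oxy)-2-hydroxybenzaldehyde | O=Cc1ccc(OCc2ccc(C(C)(C)C)cc2)cc1O | intermediate
3 | 2-hydroxy-4,5-dimethoxybenzaldehyde | COc1cc(O)c(C=O)cc1OC | starting material
4 | 2-(TBB-oxy)-4,5-dimethoxybenzaldehyde | COc1cc(OCc2ccc(C(C)(C)C)cc2)c(C=O)cc1OC | intermediate
5 | 1-(TBB-oxy)-4,5-dimethoxy-2-(2-methoxyethenyl)benzene (E/Z mixture) | COC=Cc1cc(OC)c(OC)cc1OCc1ccc(C(C)(C)C)cc1 | intermediate
6 | [2-(TBB-oxy)-4,5-dimethoxyphenyl]acetaldehyde | O=CCc1cc(OC)c(OC)cc1OCc1ccc(C(C)(C)C)cc1 | intermediate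
7 | 2-fluoro-4-hydroxybenzaldehyde | O=Cc1ccc(O)cc1F | starting material
8 | 4-(TBB-oxy)-2-fluorobenzaldehyde | O=Cc1ccc(OCc2ccc(C(C)(C)C)cc2)cc1F | intermediate
9 | [4-(TBB-oxy)-2-fluorophenyl]methanol | OCc1ccc(OCc2ccc(C(C)(C)C)cc2)cc1F | intermediate
10 | 2-(3-methoxyphenyl)ethanol | COc1cccc(CCO)c1 | starting material
11 | rac-2-{hydroxy[2-(2-hydroxyethyl)-6-methoxyphenyl]methyl}-5-(TBB-oxy)phenol | COc1cccc(CCO)c1C(O)c1ccc(OCc2ccc(C(C)(C)C)cc2)cc1O | intermediate
12 | rac-2-(8-methoxyisochroman-1-yl)-5-(TBB-oxy)phenol | COc1cccc2c1C(c1ccc(OCc3ccc(C(C)(C)C)cc3)cc1O)OCC2 | intermediate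
13 | 6-{[2-(2-hydroxyethyl)-6-methoxyphenyl]methylidene}-3-(TBB-oxy)cyclohexa-2,4-dien-1-one | O=C1C=C(OCc2ccc(C(C)(C)C)cc2)C=CC1=Cc1c(OC)cccc1CCO | intermediate
14 | (3R,4S)-7-(TBB-oxy)-3-[2-(TBB-oxy)-4,5-dimethoxyphenyl]-4-[2-(2-hydroxyethyl)-6-methoxyphenyl]chroman-2-ol (anomer mixture) | COc1cc(OCc2ccc(C(C)(C)C)cc2)c([C@@H]2C(O)Oc3cc(OCc4ccc(C(C)(C)C)cc4)ccc3[C@H]2c2c(OC)cccc2CCO)cc1OC | intermediate
15 | 2-Ar*-ethanol | COc1cc(OCc2ccc(C(C)(C)C)cc2)c([C@@H]2COc3cc(OCc4ccc(C(C)(C)C)cc4)ccc3[C@H]2c2c(OC)cccc2CCO)cc1OC | intermediate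
16 | Ar*-acetaldehyde | COc1cc(OCc2ccc(C(C)(C)C)cc2)c([C@@H]2COc3cc(OCc4ccc(C(C)(C)C)cc4)ccc3[C@H]2c2c(OC)cccc2CC=O)cc1OC | intermediate
17 | (E)-2-Ar*-3-[4-(TBB-oxy)-2-fluorophenyl]acrylaldehyde (expected geometry) | COc1cc(OCc2ccc(C(C)(C)C)cc2)c([C@@H]2COc3cc(OCc4ccc(C(C)(C)C)cc4)ccc3[C@H]2c2c(OC)cccc2/C(C=O)=C\c2ccc(OCc3ccc(C(C)(C)C)cc3)cc2F)cc1OC | intermediate
18 | 2-Ar*-3-[4-(TBB-oxy)-2-fluorophenyl]propanal (epimers at C2) | COc1cc(OCc2ccc(C(C)(C)C)cc2)c([C@@H]2COc3cc(OCc4ccc(C(C)(C)C)cc4)ccc3[C@H]2c2c(OC)cccc2C(C=O)Cc2ccc(OCc3ccc(C(C)(C)C)cc3)cc2F)cc1OC | intermediate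
19 | (2R)-2-Ar*-3-[4-(TBB-oxy)-2-fluorophenyl]propan-1-ol | COc1cc(OCc2ccc(C(C)(C)C)cc2)c([C@@H]2COc3cc(OCc4ccc(C(C)(C)C)cc4)ccc3[C@H]2c2c(OC)cccc2[C@H](CO)Cc2ccc(OCc3ccc(C(C)(C)C)cc3)cc2F)cc1OC | intermediate
20 | (3R,4S)-7-(TBB-oxy)-3-[2-(TBB-oxy)-4,5-dimethoxyphenyl]-4-{2-methoxy-6-[(3R)-7-(TBB-oxy)chroman-3-yl]phenyl}chroman | COc1cc(OCc2ccc(C(C)(C)C)cc2)c([C@@H]2COc3cc(OCc4ccc(C(C)(C)C)cc4)ccc3[C@H]2c2c(OC)cccc2[C@@H]2COc3cc(OCc4ccc(C(C)(C)C)cc4)ccc3C2)cc1OC | intermediate
21 | ring D pinacol boronate of 20 (boron para to the upper chroman) | COc1cc(OCc2ccc(C(C)(C)C)cc2)c([C@@H]2COc3cc(OCc4ccc(C(C)(C)C)cc4)ccc3[C@H]2c2c(OC)cc(B3OC(C)(C)C(C)(C)O3)cc2[C@@H]2COc3cc(OCc4ccc(C(C)(C)C)cc4)ccc3C2)cc1OC | intermediate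
22 | (3R,4S)-7-(TBB-oxy)-3-[2-(TBB-oxy)-4,5-dimethoxyphenyl]-4-{4-hydroxy-2-methoxy-6-[(3R)-7-(TBB-oxy)chroman-3-yl]phenyl}chroman | COc1cc(OCc2ccc(C(C)(C)C)cc2)c([C@@H]2COc3cc(OCc4ccc(C(C)(C)C)cc4)ccc3[C@H]2c2c(OC)cc(O)cc2[C@@H]2COc3cc(OCc4ccc(C(C)(C)C)cc4)ccc3C2)cc1OC | intermediate
23 | (3R,4S)-3-(2-hydroxy-4,5-dimethoxyphenyl)-4-{4-hydroxy-2-[(3R)-7-hydroxychroman-3-yl]-6-methoxyphenyl}chroman-7-ol | COc1cc(O)c([C@@H]2COc3cc(O)ccc3[C@H]2c2c(OC)cc(O)cc2[C@@H]2COc3cc(O)ccc3C2)cc1OC | target

**Step count and risks**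

Total steps: 13. Longest linear sequence: 9 steps (steps 2, 3, 4, 8, 9, 10, 11, 12, 13, from compound 3 to 23).

Steps most likely to fail:

1. Step 10 (proposed new method). What may go wrong:
   - self-condensation of the arylacetaldehyde instead of the cross-aldol;
   - displacement of fluoride on the carbonyl-activated fluoro aldehyde by an alkoxide before the C–C bond exists;
   - loss of configuration at lower C3 through re-oxidation of the alcohol before ring closure;
   - a mismatch between catalyst and substrate chirality.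

   Fallback with known chemistry, from 15 back to 20: the primary alcohol of 15 is oxidised (TEMPO, PhI(OAc)2, MeCN/H2O) to arylacetic acid F1. F1 is coupled through its pivaloyl mixed anhydride with lithiated (R)-4-benzyloxazolidin-2-one to imide F2. The sodium enolate of F2 (NaHMDS, THF, −78 °C) is alkylated, anti to the benzyl group of the auxiliary, with benzyl bromide F3 (made from 9 with PBr3) to give alkylated imide F4. LiBH4 then releases fluoro alcohol 19, and KOtBu in THF/DMPU closes ring F by intramolecular SNAr, which returns to the route at 20.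

2. Step 8. What may go wrong: slow ionisation of the isochroman, sluggish addition to the hindered quinone methide, self-aldol of 6, or poor facial selectivity at C4.

   Fallback, from 12 and 6 back to 14: 6 is condensed with benzyl carbamate (TsOH cat., toluene, Dean–Stark trap) to (E)-enecarbamate F5. A chiral BINOL-derived phosphoric acid (TRIP, enantiomer chosen for 4S; 10 mol %, CHCl3, rt) both ionises 12 and directs the addition of F5 to the hydrogen-bonded quinone methide, giving 2-(benzyloxycarbonylamino)chroman F6. Mild aqueous acid (1 M HCl, THF) hydrolyses the N,O-aminal and returns to the route at lactol 14.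

3. Step 11. What may go wrong: incomplete or unselective C–H borylation (competing reaction at the less hindered TBB positions, or catalyst inhibition by the polyether).

   Fallback, from 20 back to 22: a rhodium-catalysed arene C–H silylation, which is even more sensitive to ortho substituents ([Rh(coe)2OH]2, a bulky biaryl bisphosphine, HSiMe(OSiMe3)2, cyclohexene as hydrogen acceptor, THF, 50–80 °C), gives aryl silane F7. Tamao–Fleming oxidation (H2O2, TBAF, KHCO3, THF/MeOH) converts C–Si into C–OH and returns to the route at 22.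

**Further compounds**
F1 | step 10 | Ar*-acetic acid | COc1cc(OCc2ccc(C(C)(C)C)cc2)c([C@@H]2COc3cc(OCc4ccc(C(C)(C)C)cc4)ccc3[C@H]2c2c(OC)cccc2CC(=O)O)cc1OC
F2 | step 10 | (4R)-4-benzyl-3-(Ar*-acetyl)oxazolidin-2-one | COc1cc(OCc2ccc(C(C)(C)C)cc2)c([C@@H]2COc3cc(OCc4ccc(C(C)(C)C)cc4)ccc3[C@H]2c2c(OC)cccc2CC(=O)N2C(=O)OC[C@H]2Cc2ccccc2)cc1OC
F3 | step 10 | 4-(TBB-oxy)-2-fluorobenzyl bromide | BrCc1ccc(OCc2ccc(C(C)(C)C)cc2)cc1F
F4 | step 10 | (4R)-4-benzyl-3-{(2R)-2-Ar*-3-[4-(TBB-oxy)-2-fluorophenyl]propanoyl}oxazolidin-2-one | COc1cc(OCc2ccc(C(C)(C)C)cc2)c([C@@H]2COc3cc(OCc4ccc(C(C)(C)C)cc4)ccc3[C@H]2c2c(OC)cccc2[C@H](C(=O)N2C(=O)OC[C@H]2Cc2ccccc2)Cc2ccc(OCc3ccc(C(C)(C)C)cc3)cc2F)cc1OC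
F5 | step 8 | benzyl (E)-{2-[2-(TBB-oxy)-4,5-dimethoxyphenyl]ethenyl}carbamate | O=C(OCc1ccccc1)N/C=C/c1cc(OC)c(OC)cc1OCc1ccc(C(C)(C)C)cc1
F6 | step 8 | benzyl {(3R,4S)-7-(TBB-oxy)-3-[2-(TBB-oxy)-4,5-dimethoxyphenyl]-4-[2-(2-hydroxyethyl)-6-methoxyphenyl]chroman-2-yl}carbamate (C2 epimers) | COc1cc(OCc2ccc(C(C)(C)C)cc2)c([C@@H]2C(NC(=O)OCc3ccccc3)Oc3cc(OCc4ccc(C(C)(C)C)cc4)ccc3[C@H]2c2c(OC)cccc2CCO)cc1OC
F7 | step 11 | ring D bis(trimethylsiloxy)methylsilyl derivative of 20 (silicon para to the upper chroman) | COc1cc(OCc2ccc(C(C)(C)C)cc2)c([C@@H]2COc3cc(OCc4ccc(C(C)(C)C)cc4)ccc3[C@H]2c2c(OC)cc([Si](C)(O[Si](C)(C)C)O[Si](C)(C)C)cc2[C@@H]2COc3cc(OCc4ccc(C(C)(C)C)cc4)ccc3C2)cc1OC
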